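**Plan**
1. Locants are cembrane numbers: C1 = ring CH carrying the acrylate carbons C15/C16/C17; C3 = CHOAc; C4 and C7 = oxolane carbons; C8 = tertiary carbinol; C11 = ketone; C12 = lactone C–O carbon. Retrosynthesis: the C15=C17 methylene is masked as CH–CH2NMe2 and the 14-membered ring is cut at C10–C11 (vinyl iodide + aldehyde). C1–C2 and C15–C17 are then cut together, leaving a seven-membered unsaturated lactone (C11–C16, C20), an oxolanyl methyl ketone enol silane (C2–C10) and Eschenmoser's salt (C17).
2. Enabling feature: in the lactone ring (O, C16, C15, C1, C14, C13, C12) C15 and C1 are the α- and β-carbons of an enoate. C3, held as a ketone, lies 1,5 to C16 and is flanked by the fully substituted oxolane carbon C4, so its enol silane can be nucleophilic only at C2.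
3. Forward order: oxepinone ring by ring-closing metathesis; oxolane ring by epoxide opening; union of the three components without ring closure; 14-membered ring by chromium-mediated C10–C11 coupling; methylene lactone unveiled last.
4. Stereochemistry: C12 from (S)-2-methylglycidol; C4 from (R)-linalool; C7 by Sharpless epoxidation and inversion on oxolane closure; C8 by chelate-controlled alkynylation of a methyl ketone; C1 from C12 across the oxepinone in the key step; C3 by chelate-controlled hydride reduction; C15 is transient.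

Key step: step 14

Remark on the chemistry: commercial (S)-2-methylglycidol and (R)-linalool are assumed to be of high enantiomeric purity, and the C11 carbinol formed in step 19 is carried as an epimer mixture because step 20 removes that centre.

**Route**

Step 1
Reactants: 1 (S)-2-methylglycidol
Product: 2 triethyl{[(2R)-2-methyloxiran-2-yl]methoxy}silane
Conditions: TESCl, imidazole, CH2Cl2, 0 °C
Reagents that add atoms: chlorotriethylsilane, CC[Si](CC)(CC)Cl
Why: Silyl ether formation at the primary hydroxyl removes the acidic proton before the Grignard step and protects the future C11 oxygen; the epoxide is untouched and the descriptor changes from S to R through the priority rules only.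

Step 2
Reactants: 2 triethyl{[(2R)-2-methyloxiran-2-yl]methoxy}silane; 3 allylmagnesium bromide
Product: 4 (2R)-2-methyl-1-(triethylsilyloxy)hex-5-en-2-ol
Conditions: CuI (10 mol %), THF, −30 °C → 0 °C; aq. NH4Cl
Reagents that add atoms: none
Why: Copper-catalysed Grignard opening of the 2,2-disubstituted epoxide (SN2 at the unhindered CH2) adds C14 and C1 and leaves the C12 centre of 1 untouched.

Step 3
Reactants: 4 (2R)-2-methyl-1-(triethylsilyloxy)hex-5-en-2-ol; 5 acryloyl chloride
Product: 6 (2R)-2-methyl-1-(triethylsilyloxy)hex-5-en-2-yl prop-2-enoate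
Conditions: i-Pr2NEt, DMAP (cat.), CH2Cl2, 0 °C → rt
Reagents that add atoms: none
Why: DMAP-catalysed acylation of the tertiary alcohol with the acid chloride (esterification) supplies C15 and C16 under non-alkoxide conditions that do not move the silyl group.

Step 4
Reactants: 6 (2R)-2-methyl-1-(triethylsilyloxy)hex-5-en-2-yl prop-2-enoate
Product: 7 (7R)-7-methyl-7-[(triethylsilyloxy)methyl]-6,7-dihydrooxepin-2(5H)-one
Conditions: second-generation Grubbs catalyst RuCl2(=CHPh)(PCy3)(H2IMes) (5 mol %), CH2Cl2 (0.005 M), 40 °C
Reagents that add atoms: none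
Why: Ring-closing metathesis between the acrylate and the terminal alkene, helped by the quaternary C12 (Thorpe–Ingold effect), should close the seven-membered unsaturated lactone with loss of ethene.

Step 5
Reactants: 8 (R)-linalool
Product: 9 (2E,6R)-2,6-dimethylocta-2,7-diene-1,6-diol
Conditions: SeO2 (cat.), salicylic acid (cat.), t-BuOOH, CH2Cl2, rt
Reagents that add atoms: tert-butyl hydroperoxide, CC(C)(C)OO
Why: Selenium dioxide allylic oxidation (ene reaction, then [2,3]-sigmatropic shift) should hydroxylate the methyl group trans to the chain on the trisubstituted alkene and give the (E)-allylic alcohol, while the vinyl group stays inert.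

Step 6
Reactants: 9 (2E,6R)-2,6-dimethylocta-2,7-diene-1,6-diol
Product: 11 (2S)-2-[(2R,5R)-5-ethenyl-5-methyloxolan-2-yl]propane-1,2-diol, via epoxy alcohol 10 (not isolated)
Conditions: Ti(OiPr)4 (cat.), L-(+)-diethyl tartrate (cat.), t-BuOOH, 4 Å MS, CH2Cl2, −20 °C; then CSA (cat.), 0 °C → rt
Reagents that add atoms: tert-butyl hydroperoxide, CC(C)(C)OO
Why: Sharpless asymmetric epoxidation of the primary allylic alcohol with L-(+)-tartrate should give the (2S,3S)-epoxide 10 under reagent control (the tertiary vinyl carbinol is not a substrate), and acid-promoted 5-exo-tet attack of the C4 hydroxyl on C7 with inversion then closes the oxolane with C7 (R) and the C3 and C8 arms trans.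

Step 7
Reactants: 11 (2S)-2-[(2R,5R)-5-ethenyl-5-methyloxolan-2-yl]propane-1,2-diol
Product: 12 1-[(2R,5R)-5-ethenyl-5-methyloxolan-2-yl]ethan-1-one
Conditions: NaIO4, THF/H2O, 0 °C → rt
Reagents that add atoms: none
Why: Periodate glycol cleavage excises the hydroxymethyl carbon and leaves C8 as a methyl ketone under near-neutral conditions that should not epimerise C7; the C8 configuration from step 6, opposite to the one required, is deliberately erased here.

Step 8
Reactants: 12 1-[(2R,5R)-5-ethenyl-5-methyloxolan-2-yl]ethan-1-one; 13 ethynyltrimethylsilane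
Product: 15 (2R)-2-[(2R,5R)-5-ethenyl-5-methyloxolan-2-yl]-4-(trimethylsilyl)but-3-yn-2-ol, via bromomagnesium acetylide 14 (not isolated)
Conditions: 13, EtMgBr, THF, 0 °C → rt; then 12, CH2Cl2, −78 °C → −20 °C; aq. NH4Cl
Reagents that add atoms: none
Why: Cram-chelate-controlled Grignard addition: magnesium should bridge the ketone and oxolane oxygens so that the acetylide attacks C8 from the side of the C7 hydrogen and not from the side of the ring, which sets the C8 carbinol (R) with C19 as the methyl group and C9–C10 as the alkyne.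

Step 9
Reactants: 15 (2R)-2-[(2R,5R)-5-ethenyl-5-methyloxolan-2-yl]-4-(trimethylsilyl)but-3-yn-2-ol
Product: 16 triethylsilyl ether of 15
Conditions: TESOTf, 2,6-lutidine, CH2Cl2, −78 °C → 0 °C
Reagents that add atoms: triethylsilyl trifluoromethanesulfonate, CC[Si](CC)(CC)OS(=O)(=O)C(F)(F)F
Why: Silylation with a silyl triflate and a hindered pyridine base is the standard protection of a hindered tertiary alcohol.

Step 10
Reactants: 16 triethylsilyl ether of 15
Product: 17 1-[(2R,5R)-2-methyl-5-[(2R)-2-(triethylsilyloxy)-4-(trimethylsilyl)but-3-yn-2-yl]oxolan-2-yl]ethan-1-one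
Conditions: PdCl2 (10 mol %), CuCl, O2 (1 atm), DMF/H2O (7:1), rt
Reagents that add atoms: water, O
Why: Tsuji–Wacker oxidation should convert the only alkene, the vinyl group on C4, into the methyl ketone by Markovnikov hydroxypalladation, the hindered silylalkyne and the silyl ether being inert at room temperature.

Step 11
Reactants: 17 1-[(2R,5R)-2-methyl-5-[(2R)-2-(triethylsilyloxy)-4-(trimethylsilyl)but-3-yn-2-yl]oxolan-2-yl]ethan-1-one
Product: 18 1-[(2R,5R)-2-methyl-5-[(2R)-2-(triethylsilyloxy)but-3-yn-2-yl]oxolan-2-yl]ethan-1-one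
Conditions: K2CO3 (cat.), MeOH, 0 °C → rt
Reagents that add atoms: none
Why: Carbonate-catalysed methanolysis of the C(sp)–Si bond frees the terminal alkyne while the hindered tertiary triethylsilyl ether and the non-epimerisable ketone remain.

Step 12
Reactants: 18 1-[(2R,5R)-2-methyl-5-[(2R)-2-(triethylsilyloxy)but-3-yn-2-yl]oxolan-2-yl]ethan-1-one
Product: 20 1-[(2R,5R)-5-[(2R,3E)-4-iodo-2-(triethylsilyloxy)but-3-en-2-yl]-2-methyloxolan-2-yl]ethan-1-one, via vinylstannane 19 (not isolated)
Conditions: Bu3SnH, PdCl2(PPh3)2 (cat.), THF, 0 °C; then I2, CH2Cl2, 0 °C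
Reagents that add atoms: iodine, II
Why: Palladium-catalysed syn-hydrostannation should place tin on the terminal carbon of the hindered propargylic ether, and iododestannylation with retention then gives the (E)-vinyl iodide.

Step 13
Reactants: 20 1-[(2R,5R)-5-[(2R,3E)-4-iodo-2-(triethylsilyloxy)but-3-en-2-yl]-2-methyloxolan-2-yl]ethan-1-one
Product: 21 triethyl{[(2R,3E)-4-iodo-2-[(2R,5R)-5-methyl-5-[1-(trimethylsilyloxy)ethenyl]oxolan-2-yl]but-3-en-2-yl]oxy}silane
Conditions: TMSOTf, Et3N, CH2Cl2, 0 °C
Reagents that add atoms: trimethylsilyl trifluoromethanesulfonate, C[Si](C)(C)OS(=O)(=O)C(F)(F)F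
Why: Soft enolisation to the silyl enol ether can occur only toward C2 because C4 is fully substituted, and it leaves the vinyl iodide untouched.

Step 14
Reactants: 7 (7R)-7-methyl-7-[(triethylsilyloxy)methyl]-6,7-dihydrooxepin-2(5H)-one; 21 enol silane of ketone 20; 22 Eschenmoser's salt (N,N-dimethylmethaniminium iodide)
Product: 24 Mannich base (3S,4R,7R)-3-[(dimethylamino)methyl]-7-methyl-7-[(triethylsilyloxy)methyl]oxepan-2-one bearing at C4 the 2-oxoethyl chain that ends in the oxolane of 20, via silyl ketene acetal 23 (not isolated)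
Conditions: TMSOTf (0.2 equiv), CH2Cl2, −78 °C; then 22, −78 °C → rt; aq. NaHCO3
Reagents that add atoms: none
Why: This is a Mukaiyama–Michael addition followed by Mannich capture, the known three-component conjugate addition–enolate trapping sequence: TMSOTf silylates the lactone carbonyl of 7, enol silane 21 adds through C2 to C1, and transfer of the trimethylsilyl group gives the cyclic silyl ketene acetal 23 and returns the catalyst. Eschenmoser's salt 22 then alkylates C15 of 23, so that C1–C2 and C15–C17 are formed in one flask and no ring is closed. C1 is controlled by the quaternary C12: in the sofa-like conformer that keeps the larger silyloxymethyl group pseudo-equatorial, the C20 methyl group is pseudo-axial and C13 is tipped to the opposite face, so 21 is expected to approach C1 from the face that carries C20, away from C13 and from the silyloxymethyl arm, which gives C1 (R) with C2 and C11 trans across the lactone. C15 is set by the new side chain on C1, the iminium ion entering anti to it (trans-3,4-disubstituted oxepanone), and this centre disappears again in step 23. The step needs 1,4- over 1,2-addition and C- over O-aminomethylation, which the silyl-activated enoate and the soft silyl nucleophiles secure, and the nucleophile is regiochemically unambiguous because the ketone of 21 is flanked by the fully substituted C4; low temperature and a substoichiometric amount of TMSOTf spare the tertiary lactone C–O bond and the silyl ethers.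

Step 15
Reactants: 24 Mannich base
Product: 25 C3 alcohol (3S)
Conditions: Zn(BH4)2, Et2O, −30 °C; aq. NH4Cl
Reagents that add atoms: none
Why: Chelation-controlled hydride reduction: zinc should bridge the C3 carbonyl and the oxolane oxygen, and hydride then enters from the face of the C18 methyl group because the other face is covered by the oxolane ring, giving C3 (S); the non-basic reagent and low temperature are chosen to keep the new hydroxyl from attacking the lactone carbonyl.

Step 16
Reactants: 25 C3 alcohol
Product: 26 C3 acetate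
Conditions: Ac2O, pyridine, DMAP (cat.), CH2Cl2, 0 °C
Reagents that add atoms: acetic anhydride, CC(=O)OC(C)=O
Why: DMAP-catalysed acetylation installs the C3 acetate of the target and removes the hydroxyl that lies 1,5 to the lactone carbonyl.

Step 17
Reactants: 26 C3 acetate
Product: 27 C11 primary alcohol
Conditions: HF·pyridine, pyridine, THF, 0 °C
Reagents that add atoms: none
Why: Fluoride-mediated desilylation is much faster for the primary triethylsilyl ether than for the tertiary one on C8, so buffered HF·pyridine in the cold should free the C11 hydroxyl only.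

Step 18
Reactants: 27 C11 primary alcohol
Product: 28 C11 aldehyde
Conditions: Dess–Martin periodinane, CH2Cl2, 0 °C → rt
Reagents that add atoms: none
Why: Dess–Martin oxidation gives the non-enolisable aldehyde (C12 is quaternary) and tolerates the tertiary amine, the vinyl iodide, the esters and the silyl ether.

Step 19
Reactants: 28 C11 aldehyde
Product: 29 macrocyclic allylic alcohol (C11 epimers)
Conditions: CrCl2 (10 equiv), NiCl2 (2 mol %), DMSO/THF (3:1), rt, 0.002 M, slow addition of 28
Reagents that add atoms: none
Why: Nozaki–Hiyama–Kishi reaction: nickel-catalysed formation of the alkenylchromium species from the vinyl iodide and its addition to the aldehyde under high dilution should close the 14-membered ring at C10–C11 with retention of the (E)-alkene, the esters, the amine and the silyl ether being tolerated.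

Step 20
Reactants: 29 macrocyclic allylic alcohol
Product: 30 macrocyclic enone
Conditions: Dess–Martin periodinane, CH2Cl2, rt
Reagents that add atoms: none
Why: Dess–Martin oxidation of the allylic alcohol converges both C11 epimers on the C9=C10–C11 enone.

Step 21
Reactants: 30 macrocyclic enone
Product: 31 macrocyclic saturated ketone
Conditions: H2 (1 atm), Pd/C, EtOAc, rt
Reagents that add atoms: none
Why: Catalytic hydrogenation reduces the only C=C bond, the disubstituted enone alkene, and no other alkene competes because the methylene lactone is still masked as the amine.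

Step 22
Reactants: 31 macrocyclic saturated ketone
Product: 32 C8 tertiary alcohol
Conditions: HF·pyridine, THF, rt
Reagents that add atoms: none
Why: Fluoride desilylation at room temperature removes the remaining tertiary silyl ether without touching acetate, lactone or ketone.

Step 23
Reactants: 32 C8 tertiary alcohol
Product: 34 CNP0198878.1, via trimethylammonium iodide 33 (not isolated)
Conditions: MeI, CH2Cl2/MeOH, rt; then aq. NaHCO3, rt
Reagents that add atoms: none
Why: Quaternisation of the tertiary amine with methyl iodide and E1cB (Hofmann-type) elimination of trimethylamine from the β-ammonio lactone on mild base unveil the α-methylene lactone under conditions that leave the tertiary alcohol, acetate and ketone alone.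

**Compound list**

1 | (S)-2-methylglycidol | OC[C@@]1(C)CO1 | starting material
2 | triethyl{[(2R)-2-methyloxiran-2-yl]methoxy}silane | CC[Si](CC)(CC)OC[C@@]1(C)CO1 | intermediate
3 | allylmagnesium bromide | C=CC[Mg]Br | starting material
4 | (2R)-2-methyl-1-(triethylsilyloxy)hex-5-en-2-ol | CC[Si](CC)(CC)OC[C@@](O)(C)CCC=C | intermediate
5 | acryloyl chloride | C=CC(=O)Cl | starting material
6 | (2R)-2-methyl-1-(triethylsilyloxy)hex-5-en-2-yl prop-2-enoate | CC[Si](CC)(CC)OC[C@@](OC(=O)C=C)(C)CCC=C | intermediate
7 | (7R)-7-methyl-7-[(triethylsilyloxy)methyl]-6,7-dihydrooxepin-2(5H)-one | O=C1C=CCC[C@](C)(CO[Si](CC)(CC)CC)O1 | intermediate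
8 | (R)-linalool, (3R)-3,7-dimethylocta-1,6-dien-3-ol | C=C[C@](C)(O)CCC=C(C)C | starting material
9 | (2E,6R)-2,6-dimethylocta-2,7-diene-1,6-diol | C=C[C@](C)(O)CC/C=C(\C)CO | intermediate
10 | (3R)-5-[(2S,3S)-3-(hydroxymethyl)-3-methyloxiran-2-yl]-3-methylpent-1-en-3-ol | C=C[C@](C)(O)CC[C@@H]1O[C@@]1(C)CO | intermediate
11 | (2S)-2-[(2R,5R)-5-ethenyl-5-methyloxolan-2-yl]propane-1,2-diol | C=C[C@@]1(C)CC[C@@H](O1)[C@@](C)(O)CO | intermediate
12 | 1-[(2R,5R)-5-ethenyl-5-methyloxolan-2-yl]ethan-1-one | C=C[C@@]1(C)CC[C@@H](O1)C(C)=O | intermediate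
13 | ethynyltrimethylsilane | C#C[Si](C)(C)C | starting material
14 | bromo[(trimethylsilyl)ethynyl]magnesium | C[Si](C)(C)C#C[Mg]Br | intermediate
15 | (2R)-2-[(2R,5R)-5-ethenyl-5-methyloxolan-2-yl]-4-(trimethylsilyl)but-3-yn-2-ol | C=C[C@@]1(C)CC[C@@H](O1)[C@](C)(O)C#C[Si](C)(C)C | intermediate
16 | {[(2R)-2-[(2R,5R)-5-ethenyl-5-methyloxolan-2-yl]-4-(trimethylsilyl)but-3-yn-2-yl]oxy}triethylsilane | C=C[C@@]1(C)CC[C@@H](O1)[C@](C)(O[Si](CC)(CC)CC)C#C[Si](C)(C)C | intermediate
17 | 1-[(2R,5R)-2-methyl-5-[(2R)-2-(triethylsilyloxy)-4-(trimethylsilyl)but-3-yn-2-yl]oxolan-2-yl]ethan-1-one | CC(=O)[C@@]1(C)CC[C@@H](O1)[C@](C)(O[Si](CC)(CC)CC)C#C[Si](C)(C)C | intermediate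
18 | 1-[(2R,5R)-2-methyl-5-[(2R)-2-(triethylsilyloxy)but-3-yn-2-yl]oxolan-2-yl]ethan-1-one | CC(=O)[C@@]1(C)CC[C@@H](O1)[C@](C)(O[Si](CC)(CC)CC)C#C | intermediate
19 | 1-[(2R,5R)-2-methyl-5-[(2R,3E)-4-(tributylstannyl)-2-(triethylsilyloxy)but-3-en-2-yl]oxolan-2-yl]ethan-1-one | CC(=O)[C@@]1(C)CC[C@@H](O1)[C@](C)(O[Si](CC)(CC)CC)/C=C/[Sn](CCCC)(CCCC)CCCC | intermediate
20 | 1-[(2R,5R)-5-[(2R,3E)-4-iodo-2-(triethylsilyloxy)but-3-en-2-yl]-2-methyloxolan-2-yl]ethan-1-one | CC(=O)[C@@]1(C)CC[C@@H](O1)[C@](C)(O[Si](CC)(CC)CC)/C=C/I | intermediate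
21 | triethyl{[(2R,3E)-4-iodo-2-[(2R,5R)-5-methyl-5-[1-(trimethylsilyloxy)ethenyl]oxolan-2-yl]but-3-en-2-yl]oxy}silane | C=C(O[Si](C)(C)C)[C@@]1(C)CC[C@@H](O1)[C@](C)(O[Si](CC)(CC)CC)/C=C/I | intermediate
22 | Eschenmoser's salt, N,N-dimethylmethaniminium iodide | C=[N+](C)C.[I-] | starting material
23 | trimethylsilyl ketene acetal of the Michael adduct: (4R,7R)-7-methyl-7-[(triethylsilyloxy)methyl]-2-(trimethylsilyloxy)-4,5,6,7-tetrahydrooxepine bearing at C4 the 2-oxoethyl chain that ends in the oxolane of 20 | C[Si](C)(C)OC1=C[C@@H](CC(=O)[C@@]2(C)CC[C@@H](O2)[C@](C)(O[Si](CC)(CC)CC)/C=C/I)CC[C@](C)(CO[Si](CC)(CC)CC)O1 | intermediate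
24 | (3S,4R,7R)-3-[(dimethylamino)methyl]-4-{2-[(2R,5R)-5-[(2R,3E)-4-iodo-2-(triethylsilyloxy)but-3-en-2-yl]-2-methyloxolan-2-yl]-2-oxoethyl}-7-methyl-7-[(triethylsilyloxy)methyl]oxepan-2-one | CN(C)C[C@H]1C(=O)O[C@@](C)(CO[Si](CC)(CC)CC)CC[C@@H]1CC(=O)[C@@]1(C)CC[C@@H](O1)[C@](C)(O[Si](CC)(CC)CC)/C=C/I | intermediate
25 | alcohol from 24: the side-chain ketone is reduced to the (S)-carbinol (cembrane C3), other centres as in 24 | CN(C)C[C@H]1C(=O)O[C@@](C)(CO[Si](CC)(CC)CC)CC[C@@H]1C[C@H](O)[C@@]1(C)CC[C@@H](O1)[C@](C)(O[Si](CC)(CC)CC)/C=C/I | intermediate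
26 | acetate of 25 at the C3 hydroxyl | CN(C)C[C@H]1C(=O)O[C@@](C)(CO[Si](CC)(CC)CC)CC[C@@H]1C[C@H](OC(C)=O)[C@@]1(C)CC[C@@H](O1)[C@](C)(O[Si](CC)(CC)CC)/C=C/I | intermediate
27 | 26 with the primary silyl ether cleaved: 7-(hydroxymethyl)oxepan-2-one, tertiary silyl ether on C8 retained | CN(C)C[C@H]1C(=O)O[C@@](C)(CO)CC[C@@H]1C[C@H](OC(C)=O)[C@@]1(C)CC[C@@H](O1)[C@](C)(O[Si](CC)(CC)CC)/C=C/I | intermediate
28 | aldehyde from 27: the hydroxymethyl group on the lactone C–O carbon (C12) is oxidised to CHO | CN(C)C[C@H]1C(=O)O[C@@](C)(C=O)CC[C@@H]1C[C@H](OC(C)=O)[C@@]1(C)CC[C@@H](O1)[C@](C)(O[Si](CC)(CC)CC)/C=C/I | intermediate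
29 | macrocyclic allylic alcohol: 14-membered carbocycle C1–C14 bridged by the 4,7-oxolane and the C16–O–C12 oxepanone; 15-(dimethylaminomethyl), 3-acetoxy, 8-triethylsilyloxy, (9E)-alkene, 11-hydroxy as epimer mixture; 1R,3S,4R,7R,8R,12R,15S | CN(C)C[C@H]1C(=O)O[C@]2(C)CC[C@@H]1C[C@H](OC(C)=O)[C@@]1(C)CC[C@@H](O1)[C@](C)(O[Si](CC)(CC)CC)/C=C/C2O | intermediate
30 | macrocyclic enone: 29 with C11 as ketone conjugated to the (9E)-alkene | CN(C)C[C@H]1C(=O)O[C@]2(C)CC[C@@H]1C[C@H](OC(C)=O)[C@@]1(C)CC[C@@H](O1)[C@](C)(O[Si](CC)(CC)CC)/C=C/C2=O | intermediate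
31 | macrocyclic saturated ketone: 30 with C9–C10 reduced | CN(C)C[C@H]1C(=O)O[C@]2(C)CC[C@@H]1C[C@H](OC(C)=O)[C@@]1(C)CC[C@@H](O1)[C@](C)(O[Si](CC)(CC)CC)CCC2=O | intermediate
32 | 31 with the C8 silyl ether cleaved: 15-(dimethylaminomethyl) dihydro form of the target, 15S | CN(C)C[C@H]1C(=O)O[C@]2(C)CC[C@@H]1C[C@H](OC(C)=O)[C@@]1(C)CC[C@@H](O1)[C@](C)(O)CCC2=O | intermediate
33 | trimethylammonium iodide of 32 | C[N+](C)(C)C[C@H]1C(=O)O[C@]2(C)CC[C@@H]1C[C@H](OC(C)=O)[C@@]1(C)CC[C@@H](O1)[C@](C)(O)CCC2=O.[I-] | intermediate
34 | CNP0198878.1 (1R,3S,4R,7R,8R,12R) | C=C1C(=O)O[C@]2(C)CC[C@@H]1C[C@H](OC(C)=O)[C@@]1(C)CC[C@@H](O1)[C@](C)(O)CCC2=O | target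

**Step count**

Total: 23 steps (lactone branch steps 1–4, oxolane branch steps 5–13, union and endgame steps 14–23).
Longest linear sequence: 19 steps, from (R)-linalool 8 through steps 5–23.

**Steps most likely to fail**

Step 14. What may go wrong is weak facial discrimination at C1, because the methyl and silyloxymethyl groups on the remote C12 differ little in effective size, and ionisation of the tertiary C12–O bond of the silyl-activated lactone. The fallback replaces substrate control by auxiliary control and uses no Lewis acid; it sets out from ketone 20 and lactone 7 and returns at 24. Ketone 20 is condensed with (S)-1-amino-2-(methoxymethyl)pyrrolidine to the SAMP hydrazone F1. Its lithium azaenolate (LDA, THF, −78 °C) is added to 7 in a hydrazone Michael addition in which the chelating methoxymethyl group of the auxiliary, and not C12, selects the face of C1. The lactone enolate is trapped with 22 to give the hydrazone of the Mannich base F2, and two-phase cleavage with aqueous oxalic acid returns the auxiliary and gives 24. The antipodal auxiliary would be taken if this pairing with the C12 centre proved mismatched.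

Step 19. What may go wrong is intermolecular coupling to oligomers, or reductive loss of iodine, outrunning ring closure onto the hindered α-quaternary aldehyde.

Step 15. What may go wrong is loss of chelate control at C3 (hydride entering from the wrong carbonyl face) and acyl transfer of the lactone to the new alkoxide, which lies 1,5 to C16 and could contract the ring to a six-membered lactone. The fallback moves the control to a catalyst and passes through a non-nucleophilic boron alkoxide; it sets out from 24, returns at 25 and makes no new compound (F0). Corey–Bakshi–Shibata reduction with (R)-2-methyl-CBS-oxazaborolidine and catecholborane in toluene at −78 °C lets the catalyst distinguish the fully substituted C4 from the C2 methylene. The borate is cleaved with methanol in the cold and the crude alcohol is acetylated at once as in step 16.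

**Further compounds**

F1 | step 14 | SAMP hydrazone of ketone 20, (E)-hydrazone with (S)-1-amino-2-(methoxymethyl)pyrrolidine | C/C(=N\N1CCC[C@H]1COC)[C@@]1(C)CC[C@@H](O1)[C@](C)(O[Si](CC)(CC)CC)/C=C/I
F2 | step 14 | SAMP hydrazone of Mannich base 24 | CN(C)C[C@H]1C(=O)O[C@@](C)(CO[Si](CC)(CC)CC)CC[C@@H]1C/C(=N\N1CCC[C@H]1COC)[C@@]1(C)CC[C@@H](O1)[C@](C)(O[Si](CC)(CC)CC)/C=C/I
F0 | step 15 | none | none
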